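The 14-membered lactone is disconnected at C6–C7 (C1 = lactone carbonyl). Ring-closing metathesis of an ester-linked diene, a C6 isopropenyl carbinol and a C7 vinyl group on C8, closes the macrocycle as an E-trisubstituted C6=C7 alkene. The step exploits the C5 hydroxyl beside C6: free, it assists metathesis and then directs hydrogenation, so the C6 methyl centre is set syn to C5–OH only after the ring exists, while C8 arrives fixed from a crotylboration. Both halves descend from one aldol adduct; C3 and C9 travel as silyl-protected carbinols and are oxidised last to shield the labile C2 and C8 centres.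

Key step: step 16

Remarks on the chemistry:
- Atoms carry polyketide numbers, from C1 (lactone carbonyl) to C13 (carbinol carbon bearing the ethyl group). The target is (2R,4S,5R,6S,8S,10E,12S,13S).
- The C3 and C9 carbinol configurations are temporary and are erased in step 20.
- It is assumed that the 2-methyl-3-oxo lactone (C2) and the C8 centre keep their configuration under the buffered, base-free conditions of steps 20 and 21.

Step 1
Reactants: 1 (R)-4-benzyl-3-propanoyloxazolidin-2-one; 2 propanal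
Product: 3 (R)-4-benzyl-3-[(2R,3S)-3-hydroxy-2-methylpentanoyl]oxazolidin-2-one
Conditions: n-Bu2BOTf, Et3N, CH2Cl2, −78 to 0 °C; 2, −78 to 0 °C; then pH 7 buffer, MeOH, H2O2, 0 °C
Reagents that add atoms: none
Why: Evans syn-aldol reaction; the Z-boron enolate reacts through a Zimmerman–Traxler chair on the face away from the benzyl group, which sets the 2,3-syn pair that becomes C12/C13 in one half and C2 in the other.

Step 2
Reactants: 3 (R)-4-benzyl-3-[(2R,3S)-3-hydroxy-2-methylpentanoyl]oxazolidin-2-one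
Product: 4 (R)-4-benzyl-3-[(R)-2-methyl-3-oxopentanoyl]oxazolidin-2-one
Conditions: SO3·pyridine, DMSO, i-Pr2NEt, CH2Cl2, −10 °C
Reagents that add atoms: none
Why: Parikh–Doering oxidation gives the β-keto imide without epimerisation, because allylic strain with the imide keeps the C2 methyl centre from enolising.

Step 3
Reactants: 4 (R)-4-benzyl-3-[(R)-2-methyl-3-oxopentanoyl]oxazolidin-2-one; 5 methacrolein
Product: 6 (R)-4-benzyl-3-[(2R,4S,5S)-5-hydroxy-2,4,6-trimethyl-3-oxohept-6-enoyl]oxazolidin-2-one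
Conditions: Sn(OTf)2, Et3N, CH2Cl2, −20 °C; then 5, −78 °C
Reagents that add atoms: none
Why: Tin-mediated aldol reaction of a β-keto imide; the chelated Z-enolate of divalent tin adds under control of the C2 methyl centre to give the 2,4-anti-4,5-syn adduct, which sets C4 and C5 and brings in the C6 isopropenyl group.

Step 4
Reactants: 6 (R)-4-benzyl-3-[(2R,4S,5S)-5-hydroxy-2,4,6-trimethyl-3-oxohept-6-enoyl]oxazolidin-2-one
Product: 7 (R)-4-benzyl-3-[(2R,4S,5S)-2,4,6-trimethyl-3-oxo-5-(triethylsilyloxy)hept-6-enoyl]oxazolidin-2-one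
Conditions: Et3SiOTf, 2,6-lutidine, CH2Cl2, −78 °C
Reagents that add atoms: triethylsilyl trifluoromethanesulfonate, CC[Si](CC)(CC)OS(=O)(=O)C(F)(F)F
Why: Silyl triflate silylation of the aldol hydroxyl blocks retro-aldol cleavage and later lactonisation of C5 onto C1.

Step 5
Reactants: 7 (R)-4-benzyl-3-[(2R,4S,5S)-2,4,6-trimethyl-3-oxo-5-(triethylsilyloxy)hept-6-enoyl]oxazolidin-2-one
Product: 8 (R)-4-benzyl-3-[(2R,3S,4R,5S)-3-hydroxy-2,4,6-trimethyl-5-(triethylsilyloxy)hept-6-enoyl]oxazolidin-2-one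
Conditions: Zn(BH4)2, Et2O–CH2Cl2, −78 to −20 °C; aq NH4Cl
Reagents that add atoms: none
Why: Chelation-controlled hydride reduction (zinc bridging ketone and imide carbonyls) should give the 2,3-syn carbinol; this temporary centre parks C3 at a level at which C2 cannot enolise.

Step 6
Reactants: 8 (R)-4-benzyl-3-[(2R,3S,4R,5S)-3-hydroxy-2,4,6-trimethyl-5-(triethylsilyloxy)hept-6-enoyl]oxazolidin-2-one
Product: 9 (R)-4-benzyl-3-[(2R,3S,4R,5S)-3-(tert-butyldimethylsilyloxy)-2,4,6-trimethyl-5-(triethylsilyloxy)hept-6-enoyl]oxazolidin-2-one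
Conditions: t-BuMe2SiOTf, 2,6-lutidine, CH2Cl2, 0 °C
Reagents that add atoms: tert-butyldimethylsilyl trifluoromethanesulfonate, CC(C)(C)[Si](C)(C)OS(=O)(=O)C(F)(F)F
Why: Silylation of the hindered C3 carbinol with the reactive triflate, so that the acid can later be activated without self-acylation.

Step 7
Reactants: 9 (R)-4-benzyl-3-[(2R,3S,4R,5S)-3-(tert-butyldimethylsilyloxy)-2,4,6-trimethyl-5-(triethylsilyloxy)hept-6-enoyl]oxazolidin-2-one
Product: 11 (2R,3S,4R,5S)-3-(tert-butyldimethylsilyloxy)-2,4,6-trimethyl-5-(triethylsilyloxy)hept-6-enoic acid, via peroxy acid 10 (not isolated)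
Conditions: LiOH, H2O2, THF–H2O, 0 °C; then Na2SO3; then 1 M HCl
Reagents that add atoms: lithium hydroperoxide (from LiOH and H2O2), [Li+].[O-]O
Why: Hydroperoxide cleavage of the N-acyl oxazolidinone attacks the exocyclic carbonyl selectively and the peracid is reduced by sulfite, which frees the acid without touching C2.

Step 8
Reactants: 3 (R)-4-benzyl-3-[(2R,3S)-3-hydroxy-2-methylpentanoyl]oxazolidin-2-one
Product: 12 (R)-4-benzyl-3-[(2R,3S)-2-methyl-3-(triethylsilyloxy)pentanoyl]oxazolidin-2-one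
Conditions: Et3SiOTf, 2,6-lutidine, CH2Cl2, −78 °C
Reagents that add atoms: triethylsilyl trifluoromethanesulfonate, CC[Si](CC)(CC)OS(=O)(=O)C(F)(F)F
Why: Silylation gives a temporary C13 protecting group that can later be removed in the presence of a tert-butyldimethylsilyl ether.

Step 9
Reactants: 12 (R)-4-benzyl-3-[(2R,3S)-2-methyl-3-(triethylsilyloxy)pentanoyl]oxazolidin-2-one
Product: 13 (2S,3S)-2-methyl-3-(triethylsilyloxy)pentan-1-ol
Conditions: LiBH4, H2O (1 equiv), Et2O, 0 °C
Reagents that add atoms: none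
Why: Reductive removal of the auxiliary; borohydride attacks the exocyclic imide carbonyl and leaves the silyl ether and both stereocentres intact.

Step 10
Reactants: 13 (2S,3S)-2-methyl-3-(triethylsilyloxy)pentan-1-ol
Product: 15 (2E,4S,5S)-4-methyl-5-(triethylsilyloxy)hept-2-enal, via aldehyde 14 (not isolated)
Conditions: Dess–Martin periodinane, NaHCO3, CH2Cl2, 0 °C to rt; then Ph3P=CHCHO, toluene, 80 °C
Reagents that add atoms: (triphenylphosphoranylidene)acetaldehyde, O=CC=P(c1ccccc1)(c1ccccc1)c1ccccc1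
Why: Buffered Dess–Martin oxidation keeps the α-centre, and the Wittig reaction with the stabilised ylide should give the E-enal that carries C9 to C13.

Step 11
Reactants: 15 (2E,4S,5S)-4-methyl-5-(triethylsilyloxy)hept-2-enal
Product: 16 (3S,4R,5E,7S,8S)-3,7-dimethyl-8-(triethylsilyloxy)deca-1,5-dien-4-ol
Conditions: (−)-Ipc2BOMe, trans-2-butene, KOt-Bu, n-BuLi, THF, −78 to −45 °C; BF3·OEt2, −78 °C; 15, −78 °C; then NaOH, H2O2
Reagents that add atoms: (E)-crotyldiisopinocampheylborane (made in the flask from trans-2-butene and (−)-Ipc2BOMe), C/C=C/CB([C@@H]1C[C@@H]2C[C@H]([C@H]1C)C2(C)C)[C@@H]1C[C@@H]2C[C@H]([C@H]1C)C2(C)C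
Why: Brown crotylboration through a closed chair transition state; the E-crotyl group gives the 8,9-anti pair and the isopinocampheyl ligands fix C8 as S, while the C9 carbinol is temporary.

Step 12
Reactants: 16 (3S,4R,5E,7S,8S)-3,7-dimethyl-8-(triethylsilyloxy)deca-1,5-dien-4-ol
Product: 17 (3S,4R,5E,7S,8S)-4-(tert-butyldimethylsilyloxy)-3,7-dimethyl-8-(triethylsilyloxy)deca-1,5-diene
Conditions: t-BuMe2SiOTf, 2,6-lutidine, CH2Cl2, −78 to 0 °C
Reagents that add atoms: tert-butyldimethylsilyl trifluoromethanesulfonate, CC(C)(C)[Si](C)(C)OS(=O)(=O)C(F)(F)F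
Why: Silylation masks the temporary C9 carbinol with a group that outlasts the triethylsilyl ether.

Step 13
Reactants: 17 (3S,4R,5E,7S,8S)-4-(tert-butyldimethylsilyloxy)-3,7-dimethyl-8-(triethylsilyloxy)deca-1,5-diene
Product: 18 (3S,4S,5E,7R,8S)-7-(tert-butyldimethylsilyloxy)-4,8-dimethyldeca-5,9-dien-3-ol
Conditions: PPTS (cat.), MeOH–CH2Cl2, 0 °C
Reagents that add atoms: none
Why: Selective acid-catalysed methanolysis removes the more labile triethylsilyl ether and leaves the tert-butyldimethylsilyl ether, which frees the C13 hydroxyl.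

Step 14
Reactants: 11 (2R,3S,4R,5S)-3-(tert-butyldimethylsilyloxy)-2,4,6-trimethyl-5-(triethylsilyloxy)hept-6-enoic acid; 18 (3S,4S,5E,7R,8S)-7-(tert-butyldimethylsilyloxy)-4,8-dimethyldeca-5,9-dien-3-ol
Product: 20 (3S,4S,5E,7R,8S)-7-(tert-butyldimethylsilyloxy)-4,8-dimethyldeca-5,9-dien-3-yl (2R,3S,4R,5S)-3-(tert-butyldimethylsilyloxy)-2,4,6-trimethyl-5-(triethylsilyloxy)hept-6-enoate, via mixed anhydride 19 (not isolated)
Conditions: 2,4,6-trichlorobenzoyl chloride, Et3N, THF, rt; then 18, DMAP, toluene, rt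
Reagents that add atoms: none
Why: Yamaguchi esterification; DMAP delivers the aliphatic acyl group of the mixed anhydride to the hindered C13 hydroxyl, joining the halves without epimerising C2.

Step 15
Reactants: 20 (3S,4S,5E,7R,8S)-7-(tert-butyldimethylsilyloxy)-4,8-dimethyldeca-5,9-dien-3-yl (2R,3S,4R,5S)-3-(tert-butyldimethylsilyloxy)-2,4,6-trimethyl-5-(triethylsilyloxy)hept-6-enoate
Product: 21 (3S,4S,5E,7R,8S)-7-(tert-butyldimethylsilyloxy)-4,8-dimethyldeca-5,9-dien-3-yl (2R,3S,4S,5S)-3-(tert-butyldimethylsilyloxy)-5-hydroxy-2,4,6-trimethylhept-6-enoate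
Conditions: HF·pyridine, pyridine, THF, 0 °C
Reagents that add atoms: none
Why: Selective desilylation; buffered fluoride cleaves the triethylsilyl ether far faster than the two tert-butyldimethylsilyl ethers, and the buffered, non-nucleophilic medium with direct use should limit δ-lactonisation of the free C5 hydroxyl onto C1.

Step 16
Reactants: 21 (3S,4S,5E,7R,8S)-7-(tert-butyldimethylsilyloxy)-4,8-dimethyldeca-5,9-dien-3-yl (2R,3S,4S,5S)-3-(tert-butyldimethylsilyloxy)-5-hydroxy-2,4,6-trimethylhept-6-enoate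
Product: 22 (2R,3S,4S,5S,6E,8S,9R,10E,12S,13S)-3,9-bis(tert-butyldimethylsilyloxy)-5-hydroxy-2,4,6,8,12-pentamethylpentadeca-6,10-dien-13-olide
Conditions: second-generation Hoveyda–Grubbs catalyst RuCl2(H2IMes)(=CH-C6H4-2-O-i-Pr) (10 mol %), 1,4-benzoquinone (20 mol %), toluene (1 mM), 80 °C, argon sparge
Reagents that add atoms: none
Why: Ring-closing olefin metathesis (Chauvin mechanism): the ruthenium alkylidene loads on the unhindered C7 vinyl group, adds across the C6 isopropenyl alkene through a ruthenacyclobutane and, after cycloreversion, releases ethylene and the C6=C7 alkene. The closest known reaction type is macrocyclic ring-closing metathesis of a 1,1-disubstituted with a monosubstituted alkene to a trisubstituted cycloalkene in macrolactone synthesis. The 14-membered ring is closed in a single macrocyclisation in which the new alkene lies inside the ring. No stereocentre is created; the one new stereo-element, the alkene geometry, should be E because metathesis is reversible and the Z isomer would force the branched C5 and C8 carbons cis across the alkene (allylic 1,3-strain), whereas E places only the C6 methyl cis to C8. The step needs site selectivity and ring closure over oligomerisation: the internal C10=C11 alkene is trans-disubstituted and flanked by the C9 silyl ether and C12, so it should stay a spectator; high dilution favours the ring; the free allylic C5 hydroxyl assists engagement of the hindered alkene; and benzoquinone suppresses hydride-induced alkene migration towards C8.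

Step 17
Reactants: 22 (2R,3S,4S,5S,6E,8S,9R,10E,12S,13S)-3,9-bis(tert-butyldimethylsilyloxy)-5-hydroxy-2,4,6,8,12-pentamethylpentadeca-6,10-dien-13-olide
Product: 23 (2R,3S,4S,5R,6S,8S,9S,10E,12S,13S)-3,9-bis(tert-butyldimethylsilyloxy)-5-hydroxy-2,4,6,8,12-pentamethylpentadec-10-en-13-olide
Conditions: [Rh(nbd)(dppb)]BF4 (10 mol %), H2 (60 atm), CH2Cl2, rt
Reagents that add atoms: none
Why: Hydroxyl-directed hydrogenation; rhodium bound to the C5 hydroxyl delivers H2 to the alkene face syn to oxygen in the rotamer with C5–H beside the C6 methyl (allylic 1,2-strain minimised, the E geometry keeps 1,3-strain small), which sets C6 as S (5,6-syn), while the C10=C11 alkene has no binding group and high pressure suppresses migration towards C8.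

Step 18
Reactants: 23 (2R,3S,4S,5R,6S,8S,9S,10E,12S,13S)-3,9-bis(tert-butyldimethylsilyloxy)-5-hydroxy-2,4,6,8,12-pentamethylpentadec-10-en-13-olide
Product: 24 (2R,3S,4S,5R,6S,8S,9S,10E,12S,13S)-5-(allyloxycarbonyloxy)-3,9-bis(tert-butyldimethylsilyloxy)-2,4,6,8,12-pentamethylpentadec-10-en-13-olide
Conditions: allyl chloroformate, pyridine, DMAP (cat.), CH2Cl2, 0 °C to rt
Reagents that add atoms: allyl chloroformate, C=CCOC(=O)Cl
Why: Acylation caps the only free hydroxyl as an allyl carbonate, which survives fluoride and oxidation and can leave later under neutral conditions.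

Step 19
Reactants: 24 (2R,3S,4S,5R,6S,8S,9S,10E,12S,13S)-5-(allyloxycarbonyloxy)-3,9-bis(tert-butyldimethylsilyloxy)-2,4,6,8,12-pentamethylpentadec-10-en-13-olide
Product: 25 (2R,3S,4R,5R,6S,8S,9S,10E,12S,13S)-5-(allyloxycarbonyloxy)-3,9-dihydroxy-2,4,6,8,12-pentamethylpentadec-10-en-13-olide
Conditions: HF·pyridine, pyridine, THF, 0 °C to rt
Reagents that add atoms: none
Why: Fluoride-mediated desilylation frees the C3 and C9 carbinols, while carbonate and lactone are inert to buffered HF.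

Step 20
Reactants: 25 (2R,3S,4R,5R,6S,8S,9S,10E,12S,13S)-5-(allyloxycarbonyloxy)-3,9-dihydroxy-2,4,6,8,12-pentamethylpentadec-10-en-13-olide
Product: 26 (2R,4S,5R,6S,8S,10E,12S,13S)-5-(allyloxycarbonyloxy)-2,4,6,8,12-pentamethyl-3,9-dioxopentadec-10-en-13-olide
Conditions: Dess–Martin periodinane, NaHCO3, CH2Cl2, 0 °C to rt
Reagents that add atoms: none
Why: Dess–Martin oxidation converts both carbinols at once into the C3 ketone and the C9 enone under buffered, base-free conditions that should leave the now labile C2 and C8 centres and the β-carbonate untouched.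

Step 21
Reactants: 26 (2R,4S,5R,6S,8S,10E,12S,13S)-5-(allyloxycarbonyloxy)-2,4,6,8,12-pentamethyl-3,9-dioxopentadec-10-en-13-olide
Product: 27 (2R,4S,5R,6S,8S,10E,12S,13S)-5-hydroxy-2,4,6,8,12-pentamethyl-3,9-dioxopentadec-10-en-13-olide (target)
Conditions: Pd(PPh3)4 (5 mol %), dimedone, THF, rt
Reagents that add atoms: none
Why: Tsuji–Trost-type deallylation; zerovalent palladium ionises the allyl carbonate, CO2 is lost and the far more acidic dimedone traps the allyl fragment, so the C5 hydroxyl is released under neutral conditions that avoid enolisation at C2 and β-elimination.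

Compound list
1 | (R)-4-benzyl-3-propanoyloxazolidin-2-one | CCC(=O)N1[C@H](Cc2ccccc2)COC1=O | starting material
2 | propanal | CCC=O | starting material
3 | (R)-4-benzyl-3-[(2R,3S)-3-hydroxy-2-methylpentanoyl]oxazolidin-2-one | O=C(N1[C@H](Cc2ccccc2)COC1=O)[C@H](C)[C@@H](O)CC | intermediate
4 | (R)-4-benzyl-3-[(R)-2-methyl-3-oxopentanoyl]oxazolidin-2-one | O=C(N1[C@H](Cc2ccccc2)COC1=O)[C@H](C)C(=O)CC | intermediate
5 | methacrolein (2-methylprop-2-enal) | CC(=C)C=O | starting material
6 | (R)-4-benzyl-3-[(2R,4S,5S)-5-hydroxy-2,4,6-trimethyl-3-oxohept-6-enoyl]oxazolidin-2-one | O=C(N1[C@H](Cc2ccccc2)COC1=O)[C@H](C)C(=O)[C@@H](C)[C@H](O)C(C)=C | intermediate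
7 | (R)-4-benzyl-3-[(2R,4S,5S)-2,4,6-trimethyl-3-oxo-5-(triethylsilyloxy)hept-6-enoyl]oxazolidin-2-one | O=C(N1[C@H](Cc2ccccc2)COC1=O)[C@H](C)C(=O)[C@@H](C)[C@H](O[Si](CC)(CC)CC)C(C)=C | intermediate
8 | (R)-4-benzyl-3-[(2R,3S,4R,5S)-3-hydroxy-2,4,6-trimethyl-5-(triethylsilyloxy)hept-6-enoyl]oxazolidin-2-one | O=C(N1[C@H](Cc2ccccc2)COC1=O)[C@H](C)[C@@H](O)[C@@H](C)[C@H](O[Si](CC)(CC)CC)C(C)=C | intermediate
9 | (R)-4-benzyl-3-[(2R,3S,4R,5S)-3-(tert-butyldimethylsilyloxy)-2,4,6-trimethyl-5-(triethylsilyloxy)hept-6-enoyl]oxazolidin-2-one | O=C(N1[C@H](Cc2ccccc2)COC1=O)[C@H](C)[C@@H](O[Si](C)(C)C(C)(C)C)[C@@H](C)[C@H](O[Si](CC)(CC)CC)C(C)=C | intermediate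
10 | (2R,3S,4R,5S)-3-(tert-butyldimethylsilyloxy)-2,4,6-trimethyl-5-(triethylsilyloxy)hept-6-eneperoxoic acid | OOC(=O)[C@H](C)[C@@H](O[Si](C)(C)C(C)(C)C)[C@@H](C)[C@H](O[Si](CC)(CC)CC)C(C)=C | intermediate (not isolated)
11 | (2R,3S,4R,5S)-3-(tert-butyldimethylsilyloxy)-2,4,6-trimethyl-5-(triethylsilyloxy)hept-6-enoic acid | OC(=O)[C@H](C)[C@@H](O[Si](C)(C)C(C)(C)C)[C@@H](C)[C@H](O[Si](CC)(CC)CC)C(C)=C | intermediate
12 | (R)-4-benzyl-3-[(2R,3S)-2-methyl-3-(triethylsilyloxy)pentanoyl]oxazolidin-2-one | O=C(N1[C@H](Cc2ccccc2)COC1=O)[C@H](C)[C@@H](O[Si](CC)(CC)CC)CC | intermediate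
13 | (2S,3S)-2-methyl-3-(triethylsilyloxy)pentan-1-ol | OC[C@H](C)[C@@H](O[Si](CC)(CC)CC)CC | intermediate
14 | (2R,3S)-2-methyl-3-(triethylsilyloxy)pentanal | O=C[C@H](C)[C@@H](O[Si](CC)(CC)CC)CC | intermediate (not isolated)
15 | (2E,4S,5S)-4-methyl-5-(triethylsilyloxy)hept-2-enal | O=C/C=C/[C@H](C)[C@@H](O[Si](CC)(CC)CC)CC | intermediate
16 | (3S,4R,5E,7S,8S)-3,7-dimethyl-8-(triethylsilyloxy)deca-1,5-dien-4-ol | C=C[C@H](C)[C@H](O)/C=C/[C@H](C)[C@@H](O[Si](CC)(CC)CC)CC | intermediate
17 | (3S,4R,5E,7S,8S)-4-(tert-butyldimethylsilyloxy)-3,7-dimethyl-8-(triethylsilyloxy)deca-1,5-diene | C=C[C@H](C)[C@H](O[Si](C)(C)C(C)(C)C)/C=C/[C@H](C)[C@@H](O[Si](CC)(CC)CC)CC | intermediate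
18 | (3S,4S,5E,7R,8S)-7-(tert-butyldimethylsilyloxy)-4,8-dimethyldeca-5,9-dien-3-ol | C=C[C@H](C)[C@H](O[Si](C)(C)C(C)(C)C)/C=C/[C@H](C)[C@@H](O)CC | intermediate
19 | mixed anhydride of acid 11 with 2,4,6-trichlorobenzoic acid | O=C(OC(=O)[C@H](C)[C@@H](O[Si](C)(C)C(C)(C)C)[C@@H](C)[C@H](O[Si](CC)(CC)CC)C(C)=C)c1c(Cl)cc(Cl)cc1Cl | intermediate (not isolated)
20 | (3S,4S,5E,7R,8S)-7-(tert-butyldimethylsilyloxy)-4,8-dimethyldeca-5,9-dien-3-yl (2R,3S,4R,5S)-3-(tert-butyldimethylsilyloxy)-2,4,6-trimethyl-5-(triethylsilyloxy)hept-6-enoate | C=C[C@H](C)[C@H](O[Si](C)(C)C(C)(C)C)/C=C/[C@H](C)[C@H](CC)OC(=O)[C@H](C)[C@@H](O[Si](C)(C)C(C)(C)C)[C@@H](C)[C@H](O[Si](CC)(CC)CC)C(C)=C | intermediate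
21 | (3S,4S,5E,7R,8S)-7-(tert-butyldimethylsilyloxy)-4,8-dimethyldeca-5,9-dien-3-yl (2R,3S,4S,5S)-3-(tert-butyldimethylsilyloxy)-5-hydroxy-2,4,6-trimethylhept-6-enoate | C=C[C@H](C)[C@H](O[Si](C)(C)C(C)(C)C)/C=C/[C@H](C)[C@H](CC)OC(=O)[C@H](C)[C@@H](O[Si](C)(C)C(C)(C)C)[C@@H](C)[C@H](O)C(C)=C | intermediate
22 | (2R,3S,4S,5S,6E,8S,9R,10E,12S,13S)-3,9-bis(tert-butyldimethylsilyloxy)-5-hydroxy-2,4,6,8,12-pentamethylpentadeca-6,10-dien-13-olide | CC[C@@H]1OC(=O)[C@H](C)[C@@H](O[Si](C)(C)C(C)(C)C)[C@@H](C)[C@H](O)/C(C)=C/[C@H](C)[C@H](O[Si](C)(C)C(C)(C)C)/C=C/[C@@H]1C | intermediate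
23 | (2R,3S,4S,5R,6S,8S,9S,10E,12S,13S)-3,9-bis(tert-butyldimethylsilyloxy)-5-hydroxy-2,4,6,8,12-pentamethylpentadec-10-en-13-olide | CC[C@@H]1OC(=O)[C@H](C)[C@@H](O[Si](C)(C)C(C)(C)C)[C@@H](C)[C@H](O)[C@@H](C)C[C@H](C)[C@H](O[Si](C)(C)C(C)(C)C)/C=C/[C@@H]1C | intermediate
24 | (2R,3S,4S,5R,6S,8S,9S,10E,12S,13S)-5-(allyloxycarbonyloxy)-3,9-bis(tert-butyldimethylsilyloxy)-2,4,6,8,12-pentamethylpentadec-10-en-13-olide | CC[C@@H]1OC(=O)[C@H](C)[C@@H](O[Si](C)(C)C(C)(C)C)[C@@H](C)[C@H](OC(=O)OCC=C)[C@@H](C)C[C@H](C)[C@H](O[Si](C)(C)C(C)(C)C)/C=C/[C@@H]1C | intermediate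
25 | (2R,3S,4R,5R,6S,8S,9S,10E,12S,13S)-5-(allyloxycarbonyloxy)-3,9-dihydroxy-2,4,6,8,12-pentamethylpentadec-10-en-13-olide | CC[C@@H]1OC(=O)[C@H](C)[C@@H](O)[C@@H](C)[C@H](OC(=O)OCC=C)[C@@H](C)C[C@H](C)[C@H](O)/C=C/[C@@H]1C | intermediate
26 | (2R,4S,5R,6S,8S,10E,12S,13S)-5-(allyloxycarbonyloxy)-2,4,6,8,12-pentamethyl-3,9-dioxopentadec-10-en-13-olide | CC[C@@H]1OC(=O)[C@H](C)C(=O)[C@@H](C)[C@H](OC(=O)OCC=C)[C@@H](C)C[C@H](C)C(=O)/C=C/[C@@H]1C | intermediate
27 | (2R,4S,5R,6S,8S,10E,12S,13S)-5-hydroxy-2,4,6,8,12-pentamethyl-3,9-dioxopentadec-10-en-13-olide | CC[C@@H]1OC(=O)[C@H](C)C(=O)[C@@H](C)[C@H](O)[C@@H](C)C[C@H](C)C(=O)/C=C/[C@@H]1C | target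

Total step count: 21. Longest linear sequence: 15 steps (step 1, then steps 8 to 13 or steps 2 to 7, then steps 14 to 21).

Steps most likely to fail

Step 16 (ring-closing metathesis). The propagating alkylidene must add to a hindered 1,1-disubstituted alkene that sits next to the C5 carbinol. Ring closure may therefore stall and give way to intermolecular metathesis at the vinyl termini, alkene migration, or closure to the Z alkene. Fallback: set out from 21 and oxidise the allylic C5 hydroxyl (Dess–Martin periodinane, NaHCO3, CH2Cl2) to the seco isopropenyl ketone F1. Metathesis of F1 with the same ruthenium catalyst now engages a methacryloyl-type alkene, a class that closes to trisubstituted E-enones readily, and should give the macrocyclic C5-oxo 6E-enone F2. Reagent-controlled 1,2-reduction of the C5 ketone (2-methyl-CBS-oxazaborolidine, using the enantiomer that gives the required C5 configuration; catecholborane, toluene, −78 °C, the alkenyl side acting as the large group) should restore the (5S)-allylic alcohol, and the route is rejoined at 22.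

Step 17 (directed hydrogenation). Hydrogen may also be delivered to the unbound C10=C11 alkene, the C6=C7 alkene may migrate towards C8 and scramble that centre, or any Z alkene carried over would be reduced from the wrong face. Fallback: set out from 22 and replace the substrate-directed rhodium step by a catalyst-controlled hydrogenation with Ru(OAc)2(BINAP) (the enantiomer that matches the substrate bias and gives the (6S) product; both antipodes are equally available and would be checked side by side), H2 (100 atm), MeOH–CH2Cl2. This catalyst class turns over only alkenes that chelate through a free allylic hydroxyl, so the C10=C11 alkene is excluded by mechanism and not by sterics. The product is again 23 and no new compound arises.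

Step 20 (double oxidation). The hindered C3 carbinol may oxidise slowly, so that the β-keto lactone formed first is exposed for a long time, with enolisation at C2 or loss of the β-carbonate. Fallback: set out from 25 and oxidise in two chemoselective stages. MnO2 (CH2Cl2, rt) converts only the allylic C9 carbinol and gives the 3-hydroxy-9-oxo enone F3. The C3 carbinol is then oxidised alone under neutral perruthenate catalysis (n-Pr4N[RuO4] (cat.), N-methylmorpholine N-oxide, 4 Å molecular sieves, CH2Cl2, 0 °C) with short contact time, and the route is rejoined at 26.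

Further compounds
F1 | step 16 | (3S,4S,5E,7R,8S)-7-(tert-butyldimethylsilyloxy)-4,8-dimethyldeca-5,9-dien-3-yl (2R,3S,4R)-3-(tert-butyldimethylsilyloxy)-2,4,6-trimethyl-5-oxohept-6-enoate | C=C[C@H](C)[C@H](O[Si](C)(C)C(C)(C)C)/C=C/[C@H](C)[C@H](CC)OC(=O)[C@H](C)[C@@H](O[Si](C)(C)C(C)(C)C)[C@@H](C)C(=O)C(C)=C
F2 | step 16 | (2R,3S,4R,6E,8S,9R,10E,12S,13S)-3,9-bis(tert-butyldimethylsilyloxy)-2,4,6,8,12-pentamethyl-5-oxopentadeca-6,10-dien-13-olide | CC[C@@H]1OC(=O)[C@H](C)[C@@H](O[Si](C)(C)C(C)(C)C)[C@@H](C)C(=O)/C(C)=C/[C@H](C)[C@H](O[Si](C)(C)C(C)(C)C)/C=C/[C@@H]1C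
F0 | step 17 | none | none
F3 | step 20 | (2R,3S,4R,5R,6S,8S,10E,12S,13S)-5-(allyloxycarbonyloxy)-3-hydroxy-2,4,6,8,12-pentamethyl-9-oxopentadec-10-en-13-olide | CC[C@@H]1OC(=O)[C@H](C)[C@@H](O)[C@@H](C)[C@H](OC(=O)OCC=C)[C@@H](C)C[C@H](C)C(=O)/C=C/[C@@H]1C
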